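The strategy reads the C3(OH)–C2=C1–C6(OH) segment of the cyclohexene ring as the reduced form of an O2 adduct of a cyclohexa-1,3-diene. Its two allylic oxygens, O3 and O6, are cis to each other and anti to the cis O4/O5 pair. One sensitised singlet-oxygen [4+2] cycloaddition forms the C3–O and C6–O bonds, sets both stereocentres and moves the alkene to C1=C2. Thiourea then cuts the peroxide. The precursor is a dienyl carbinol bearing C7 on C1 and a cis-fused 4,5-acetonide. It is made from (−)-shikimic acid, which supplies C4, C5 and the whole carbon skeleton. A 6,7-silylene then allows benzoylation at O5, and finally at O7.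

Key step: step 5

Locants: compounds 1–6 carry shikimate locants. From the key step on, target locants apply: C1 bears C7, C2 is the vinylic CH, and C3–C6 are the carbinol carbons. Shikimate C2/C3/C4/C5/C6 become target C6/C5/C4/C3/C2.

Step 1
Reactants: 1 (−)-shikimic acid
Product: 3 methyl 3,4-O-isopropylideneshikimate, via methyl shikimate 2 (not isolated)
Conditions: CSA (cat.), MeOH, reflux; concentrate; then Me2C(OMe)2, acetone, rt; Et3N quench
Reagents that add atoms: methanol, CO; 2,2-dimethoxypropane, COC(C)(C)OC
Why: Fischer esterification is followed in the same flask by acid-catalysed transketalisation, in which only the cis 3,4-diol can carry an unstrained fused dioxolane, so the trans-disposed 5-OH stays free and no stereocentre is touched.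

Step 2
Reactants: 3 methyl 3,4-O-isopropylideneshikimate
Product: 4 methyl 3,4-O-isopropylidene-5-O-triflylshikimate
Conditions: Tf2O, pyridine, CH2Cl2, −20 °C; cold aqueous wash, used crude
Reagents that add atoms: triflic anhydride, O=S(=O)(OS(=O)(=O)C(F)(F)F)C(F)(F)F
Why: O-sulfonylation of the only free hydroxyl, with retention at C5, installs a leaving group reactive enough for elimination at room temperature with a weak base, which a mesylate would not allow.

Step 3
Reactants: 4 methyl 3,4-O-isopropylidene-5-O-triflylshikimate
Product: 5 methyl (3R,4S)-3,4-(isopropylidenedioxy)cyclohexa-1,5-diene-1-carboxylate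
Conditions: CsOAc, DMF, rt; product used promptly
Reagents that add atoms: none
Why: This is an anti E2 elimination in which H4 is cis to the triflate while one H6 can be antiperiplanar to it, so loss of TfOH can only run toward C6 to give the conjugated dienoate, and the weak base CsOAc avoids γ-deprotonation and aromatisation.

Step 4
Reactants: 5 methyl (3R,4S)-3,4-(isopropylidenedioxy)cyclohexa-1,5-diene-1-carboxylate
Product: 6 [(3R,4S)-3,4-(isopropylidenedioxy)cyclohexa-1,5-dien-1-yl]methanol
Conditions: iBu2AlH (2.3 equiv), CH2Cl2, −78 °C; aq. KNaC4H4O6 (potassium sodium tartrate)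
Reagents that add atoms: none
Why: 1,2-Reduction of the conjugated ester by two hydride transfers at low temperature, with a neutral tartrate work-up because the dienyl carbinol aromatises under acid, gives a diene that is more electron-rich than the ester and so a better partner for electrophilic singlet oxygen.

Step 5
Reactants: 6 [(3R,4S)-3,4-(isopropylidenedioxy)cyclohexa-1,5-dien-1-yl]methanol
Product: 8 4,5-O-isopropylidene 3,6,7-triol, via endoperoxide 7 (not isolated)
Conditions: O2, tetraphenylporphyrin (cat.), white LED, CH2Cl2, −20 °C; then thiourea (2.2 equiv), MeOH, −20 °C → rt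
Reagents that add atoms: dioxygen, O=O
Why: Sensitised singlet oxygen adds suprafacially, as the two-atom partner of a concerted [4+2] cycloaddition, to the termini C6 and C3 of the ring-held s-cis diene C6=C1–C2=C3 (target locants), so both C–O bonds form in one event and the remaining π bond ends up at C1=C2. The closest known reaction type is the photooxygenation of cyclohexa-3,5-diene-1,2-diol acetonides followed by thiourea reduction to conduritol A derivatives. The one new ring, the 1,2-dioxane bridge of the 2,3-dioxabicyclo[2.2.2]oct-5-ene 7, closes by this intermolecular cycloaddition across the 1,4-positions of the carbocycle, and it is opened again in the same flask when thiourea reduces only the weak O–O bond, sparing the alkene, the acetonide and every C–O bond. C3 and C6 are both set by approach of O2 to the diene face anti to the cis-fused dioxolane on C4/C5, and the bridge forces them to be cis to each other. O2 is symmetric, so only π-facial selectivity and chemoselectivity over the ene mode are needed: the acetonide secures the first, and the planar s-cis geometry, the electron-rich carbinol-substituted diene and the low temperature secure the second.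

Step 6
Reactants: 8 4,5-O-isopropylidene 3,6,7-triol
Product: 9 6,7-O-(di-tert-butylsilylene) 4,5-acetonide with free 3-OH
Conditions: tBu2Si(OTf)2 (1.05 equiv), 2,6-lutidine, DMF, −40 → 0 °C
Reagents that add atoms: di-tert-butylsilyl bis(triflate), CC(C)(C)[Si](OS(=O)(=O)C(F)(F)F)(OS(=O)(=O)C(F)(F)F)C(C)(C)C
Why: In this cyclic silylene formation the bis-triflate takes primary O7 first and then closes the six-membered 1,3,2-dioxasilinane on neighbouring O6, whereas C3 lies trans to C7 across the alkene, so O3 cannot be bridged and stays free.

Step 7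
Reactants: 9 6,7-O-(di-tert-butylsilylene) 4,5-acetonide with free 3-OH
Product: 10 6,7-O-(di-tert-butylsilylene) 3,4,5-triol
Conditions: 80% aq. AcOH, 45 °C
Reagents that add atoms: none
Why: In this acid-catalysed ketal hydrolysis the acetonide ionises much faster than the hindered di-tert-butylsilylene of a 1,3-diol is protonolysed, and no ring C–O bond is broken, so all four stereocentres persist.

Step 8
Reactants: 10 6,7-O-(di-tert-butylsilylene) 3,4,5-triol; 11 benzoyl chloride
Product: 13 5-O-benzoyl-6,7-O-(di-tert-butylsilylene) 3,4-diol, via 4,5-O-dibutylstannylene acetal 12 (not isolated)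
Conditions: Bu2SnO (1.05 equiv), toluene, reflux (−H2O); then BzCl (1.0 equiv), 0 °C → rt
Reagents that add atoms: benzoyl chloride 11, O=C(Cl)c1ccccc1; dibutyltin oxide, CCCC[Sn](=O)CCCC (its tin is found only in 12)
Why: In this stannylene-acetal-directed monoacylation tin bridges only the cis O4/O5 pair (O3/O4 are trans), and because the dioxasilinane contains sp2 C1, its small C7–C1–C6–O6 dihedral keeps O6 pseudoequatorial, which places O5 equatorial and O4 axial as in a 4,6-O-tethered α-mannopyranoside, whose stannylene is acylated at the equatorial oxygen.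

Step 9
Reactants: 13 5-O-benzoyl-6,7-O-(di-tert-butylsilylene) 3,4-diol
Product: 14 5-O-benzoyl 3,4,6,7-tetrol
Conditions: HF·pyridine, extra pyridine, THF, 0 °C
Reagents that add atoms: none
Why: Fluoride-driven Si–O cleavage is run under weakly acidic, pyridine-buffered conditions rather than with basic Bu4NF, so that the O5 benzoate does not migrate to O4 or O6.

Step 10
Reactants: 14 5-O-benzoyl 3,4,6,7-tetrol; 11 benzoyl chloride
Product: 15 target CNP0198957.1
Conditions: BzCl (1.05 equiv), 2,4,6-collidine, CH2Cl2–THF, −78 → −40 °C
Reagents that add atoms: benzoyl chloride 11, O=C(Cl)c1ccccc1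
Why: In this kinetically controlled acylation, one equivalent of acid chloride and a hindered weak base at low temperature let the unhindered primary allylic O7–H react far faster than the three secondary hydroxyls, in a medium too weakly basic for acyl migration.

Compound list
1 | (−)-shikimic acid, (3R,4S,5R)-3,4,5-trihydroxycyclohex-1-ene-1-carboxylic acid | O=C(O)C1=C[C@@H](O)[C@@H](O)[C@H](O)C1 | starting material
2 | methyl (−)-shikimate, (3R,4S,5R) | COC(=O)C1=C[C@@H](O)[C@@H](O)[C@H](O)C1 | intermediate
3 | methyl 3,4-O-isopropylideneshikimate (dioxolane cis-fused at O3/O4, free 5-OH trans to O4) | COC(=O)C1=C[C@H]2OC(C)(C)O[C@H]2[C@H](O)C1 | intermediate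
4 | methyl 3,4-O-isopropylidene-5-O-(trifluoromethylsulfonyl)shikimate | COC(=O)C1=C[C@H]2OC(C)(C)O[C@H]2[C@H](OS(=O)(=O)C(F)(F)F)C1 | intermediate
5 | methyl (3R,4S)-3,4-(isopropylidenedioxy)cyclohexa-1,5-diene-1-carboxylate | COC(=O)C1=C[C@H]2OC(C)(C)O[C@H]2C=C1 | intermediate
6 | [(3R,4S)-3,4-(isopropylidenedioxy)cyclohexa-1,5-dien-1-yl]methanol | OCC1=C[C@H]2OC(C)(C)O[C@H]2C=C1 | intermediate
7 | (3R,4R,5S,6S)-3,6-epidioxy-1-(hydroxymethyl)-4,5-(isopropylidenedioxy)cyclohex-1-ene, a 2,3-dioxabicyclo[2.2.2]oct-5-ene with the O–O bridge anti to the acetonide | OCC1=C[C@@H]2[C@@H]3OC(C)(C)O[C@@H]3[C@H]1OO2 | intermediate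
8 | (3R,4S,5R,6S)-1-(hydroxymethyl)-4,5-(isopropylidenedioxy)cyclohex-1-ene-3,6-diol (O3/O6 cis, anti to the acetonide) | OCC1=C[C@@H](O)[C@@H]2OC(C)(C)O[C@@H]2[C@H]1O | intermediate
9 | 6,7-O-(di-tert-butylsilylene) derivative of 8, (3R,4S,5S,6S), free 3-OH | CC(C)(C)[Si]1(C(C)(C)C)OCC2=C[C@@H](O)[C@@H]3OC(C)(C)O[C@@H]3[C@H]2O1 | intermediate
10 | 6,7-O-(di-tert-butylsilylene) 3,4,5-triol, (3R,4S,5S,6S) | CC(C)(C)[Si]1(C(C)(C)C)OCC2=C[C@@H](O)[C@H](O)[C@H](O)[C@H]2O1 | intermediate
11 | benzoyl chloride | O=C(Cl)c1ccccc1 | starting material
12 | 4,5-O-dibutylstannylene acetal of 10 | CC(C)(C)[Si]1(C(C)(C)C)OCC2=C[C@@H](O)[C@@H]3O[Sn](CCCC)(CCCC)O[C@@H]3[C@H]2O1 | intermediate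
13 | 5-O-benzoyl-6,7-O-(di-tert-butylsilylene) 3,4-diol, (3R,4S,5S,6S) | CC(C)(C)[Si]1(C(C)(C)C)OCC2=C[C@@H](O)[C@H](O)[C@H](OC(=O)c3ccccc3)[C@H]2O1 | intermediate
14 | (3R,4S,5R,6S)-5-(benzoyloxy)-1-(hydroxymethyl)cyclohex-1-ene-3,4,6-triol | OCC1=C[C@@H](O)[C@H](O)[C@H](OC(=O)c2ccccc2)[C@H]1O | intermediate
15 | [(3R,4S,5R,6S)-5-(benzoyloxy)-3,4,6-trihydroxycyclohex-1-en-1-yl]methyl benzoate, CNP0198957.1 | O=C(OCC1=C[C@@H](O)[C@H](O)[C@H](OC(=O)c2ccccc2)[C@H]1O)c1ccccc1 | target

Total step count: 10. Longest linear sequence: 10 steps, from 1 to 15.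

Steps most likely to fail

Step 8 (tin-directed benzoylation). The fused dioxasilinane may bias the half-chair too weakly. Acyl transfer would then spread over O4 and O5, or the ester would drift between them. The fallback blocks the competing oxygens instead of directing the reagent.
- Setting out from 10, the trans O3/O4 pair is tied up with butane-2,3-dione, CH(OMe)3 and catalytic CSA in MeOH. This gives the trans-fused 3,4-O-(2,3-dimethoxybutane-2,3-diyl) acetal F1. This protecting group accepts trans-diequatorial diols but not cis diols.
- O5 is then the only hydroxyl left. It is esterified with 11, pyridine and DMAP to give the diacetal 5-O-benzoate F2.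
- Aqueous TFA in CH2Cl2 removes the diacetal, and the route is rejoined at 13.

Step 5 (photooxygenation and reduction). Three processes could compete: ene-type hydroperoxidation at the allylic C–H bonds, aromatisation of the labile dienyl carbinol during irradiation, and Kornblum–DeLaMare-type rearrangement of the peroxide before it is reduced. The fallback uses two ionic C–O bond formations instead of a cycloaddition.
- Setting out from 6, buffered mCPBA (NaHCO3, CH2Cl2, 0 °C) should epoxidise the more substituted C1=C6 bond on the face anti to the acetonide. This gives the vinyl epoxide F3.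
- Pd(PPh3)4 (cat.) and AcOH in THF then open the epoxide in the Tsuji–Trost 1,4-sense. Zerovalent palladium ionises the allylic C1–O bond with inversion, and acetate attacks C3 anti to the metal. The resulting 3-O-acetate F4 therefore carries O3 cis to O6.
- K2CO3 in MeOH removes the acetate, and the route is rejoined at 8.

Step 7 (acetonide hydrolysis). The silylene may be partly lost, or opened at the primary O7–Si bond, while the ketal hydrolyses. The fallback reverses the order of events so that silicon never meets acid.
- Setting out from 8, the acetonide is hydrolysed first (acidic ion-exchange resin, MeOH–H2O) to give the free pentol F5.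
- F5 is treated with one equivalent of tBu2Si(OTf)2 in pyridine–DMF at −40 °C. As with unprotected hexopyranosides, the reagent should take the primary hydroxyl and close the six-membered ring on O6. Five-membered silylenes on the 4,5-diol are strained and labile.
- The route is rejoined at 10.

Further compounds
F1 | step 8 | 3,4-O-[(2S,3S)-2,3-dimethoxybutane-2,3-diyl] acetal of 10 (both methoxy groups axial, free 5-OH) | CC(C)(C)[Si]1(C(C)(C)C)OCC2=C[C@H]3O[C@](C)(OC)[C@@](C)(OC)O[C@@H]3[C@H](O)[C@H]2O1
F2 | step 8 | 5-O-benzoate of F1 | CC(C)(C)[Si]1(C(C)(C)C)OCC2=C[C@H]3O[C@](C)(OC)[C@@](C)(OC)O[C@@H]3[C@H](OC(=O)c4ccccc4)[C@H]2O1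
F3 | step 5 | 1,6-epoxide of 6, oxirane anti to the acetonide, C2=C3 alkene retained | OC[C@]12C=C[C@@H]3OC(C)(C)O[C@@H]3[C@H]1O2
F4 | step 5 | 3-O-acetate of 8 | OCC1=C[C@@H](OC(C)=O)[C@@H]2OC(C)(C)O[C@@H]2[C@H]1O
F5 | step 7 | (3R,4S,5R,6S)-1-(hydroxymethyl)cyclohex-1-ene-3,4,5,6-tetrol | OCC1=C[C@@H](O)[C@H](O)[C@H](O)[C@H]1O
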